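**Retrosynthetic overview**
Feature: the central ring is numbered C1, C2 (benzoate carbons), C3, C6 (4-hydroxyphenyl carbons) and C4, C5 (free hydroxyl carbons). With C1 and C4 raised to carbonyls it is a 2,5-dioxygenated 3,6-diaryl-1,4-benzoquinone in which O2 and O5 can carry different groups.
Key disconnection: cutting C1–C2 and C3–C4 leaves a four-carbon maleoyl unit C4–C5–C6–C1 (a cobaltacycle from a 3-benzyloxy-4-arylcyclobutenedione) and a two-carbon unit C2–C3 (an aryl triisopropylsilyl ynol ether). The central ring is the only ring the route builds.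
Precursors: aryllithium addition to diisopropyl squarate, acid rearrangement and isopropyl-to-benzyl exchange give the cyclobutenedione. Acetylide oxidation and O-silylation of 1-benzyloxy-4-ethynylbenzene give the siloxyalkyne.
Endgame: O2 is desilylated and the quinone reduced. O1/O2, then the only adjacent pair of free hydroxyls, are tied as a cyclic orthoformate so that O4 can be benzylated; release, dibenzoylation of O1/O2 and fourfold hydrogenolysis follow.

Key step: step 6

Remark: the target has no stereocentre; the carbinol carbon of 4 and the orthoformate carbon of 17 are transient centres formed as racemates and lost later.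

**Step 1**
Reactants: 1 1-benzyloxy-4-bromobenzene; 2 diisopropyl squarate
Product: 5 3-(4-benzyloxyphenyl)-4-isopropoxycyclobut-3-ene-1,2-dione, via aryllithium 3 (not isolated), via squarate adduct 4 (not isolated)
Conditions: n-BuLi, THF, −78 °C; 2, −78 °C; 1 M HCl quench; crude 4, conc. HCl (cat.), CH2Cl2, rt
Reagents that add atoms: none
Why: Bromine–lithium exchange, 1,2-addition of the aryllithium to one squarate carbonyl and acid-catalysed loss of isopropanol form the standard squarate-to-arylcyclobutenedione sequence, and the racemic carbinol centre of 4 disappears in the rearrangement.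

**Step 2**
Reactants: 5 3-(4-benzyloxyphenyl)-4-isopropoxycyclobut-3-ene-1,2-dione
Product: 6 3-(4-benzyloxyphenyl)-4-hydroxycyclobut-3-ene-1,2-dione
Conditions: 6 M HCl, THF, 60 °C
Reagents that add atoms: water, O
Why: Acid hydrolysis of a vinylogous ester by addition–elimination gives the strongly acidic hydroxycyclobutenedione, while the benzyl ether on the electron-poor aryl ring tolerates aqueous HCl.

**Step 3**
Reactants: 6 3-(4-benzyloxyphenyl)-4-hydroxycyclobut-3-ene-1,2-dione
Product: 7 3-benzyloxy-4-(4-benzyloxyphenyl)cyclobut-3-ene-1,2-dione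
Conditions: BnBr, Ag2O, 4 Å MS, CH2Cl2, rt, dark
Reagents that add atoms: benzyl bromide, BrCc1ccccc1
Why: Silver-assisted O-alkylation of a vinylogous acid is the classical way to squaric esters, and alkylation at either end of the vinylogous carboxylate gives the same compound.

**Step 4**
Reactants: 7 3-benzyloxy-4-(4-benzyloxyphenyl)cyclobut-3-ene-1,2-dione
Product: 8 chlorobis(triphenylphosphine)[2-benzyloxy-3-(4-benzyloxyphenyl)maleoyl]cobalt, CoCl(PPh3)2(maleoyl), a five-membered cobaltacyclopentenedione
Conditions: CoCl(PPh3)3, benzene, rt → 50 °C, Ar; precipitation with hexane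
Reagents that add atoms: CoCl(PPh3)3, Cl[Co-3]([P+](c1ccccc1)(c1ccccc1)c1ccccc1)([P+](c1ccccc1)(c1ccccc1)c1ccccc1)[P+](c1ccccc1)(c1ccccc1)c1ccccc1
Why: Oxidative addition of monovalent cobalt into the strained bond between the two carbonyl carbons (C4–C1) gives the maleoyl complex of trivalent cobalt, a C–C activation established for alkyl-, aryl- and alkoxy-substituted cyclobutenediones.

**Step 5**
Reactants: 9 1-benzyloxy-4-ethynylbenzene
Product: 12 [(4-benzyloxyphenyl)ethynyloxy]triisopropylsilane, via lithium acetylide 10 (not isolated), via lithium ynolate 11 (not isolated)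
Conditions: n-BuLi, THF, −78 °C; t-BuOOLi (from t-BuOOH and LiN(SiMe3)2), −78 → 0 °C; TIPSOTf, −78 → 0 °C; Et3N-deactivated silica
Reagents that add atoms: tert-butyl hydroperoxide, CC(C)(C)OO; triisopropylsilyl triflate, CC(C)[Si](OS(=O)(=O)C(F)(F)F)(C(C)C)C(C)C
Why: Oxygen transfer from lithium tert-butyl peroxide to the acetylide gives the ynolate, which the bulky silyl triflate traps on oxygen (the established acetylide-oxidation route to silyl ynol ethers), and with only stoichiometric base present the benzyl aryl ether is not exposed to excess alkyllithium that could start a Wittig rearrangement.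

**Step 6**
Reactants: 8 chlorobis(triphenylphosphine)maleoylcobalt complex; 12 [(4-benzyloxyphenyl)ethynyloxy]triisopropylsilane
Product: 14 2-benzyloxy-3,6-bis(4-benzyloxyphenyl)-5-(triisopropylsilyloxy)-1,4-benzoquinone, via cationic cobalt complex 13 (not isolated)
Conditions: AgBF4 (1.0 equiv), MeCN, rt, dark; filtration of AgCl under Ar; then 12, 2,6-di-tert-butyl-4-methylpyridine, ClCH2CH2Cl–MeCN, rt → 70 °C
Reagents that add atoms: none
Why: Proposed new method: AgBF4 removes chloride from 8 and gives the cationic complex 13 of trivalent cobalt, 12 displaces a labile acetonitrile, the bound alkyne inserts into one acyl–cobalt bond to give a seven-membered cobaltacycle, and reductive elimination with the second acyl expels monovalent cobalt. The closest known reaction type is the benzoquinone synthesis from cyclobutenedione-derived maleoylcobalt complexes (alkoxy-substituted ones included) and simple terminal or internal alkynes, in which a siloxyalkyne has not served as partner. The central ring is closed in a formal (4+2) mode, C1–C2 and C3–C4 being the two new bonds and reductive elimination the ring-closing event, and no stereocentre arises. The step needs head-to-tail orientation, and polarity matching should secure it: the nucleophilic aryl-bearing carbon C3 of the ynol ether pairs with C4, the ketone-like acyl beside the benzyloxy carbon, while the ketenium-like carbon C2 pairs with C1, the acyl that receives electron density from O5 as a vinylogous ester, and the same pairing results whether C1 migrates to C2 first or C3 attacks C4 first. Because free silver ion, strong acid and added Lewis acids all activate siloxyalkynes or could reverse the bias of the two acyls, AgCl and residual silver are filtered off before 12 is added, a hindered pyridine takes up traces of HBF4, and no Lewis acid promoter is used.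

**Step 7**
Reactants: 14 2-benzyloxy-3,6-bis(4-benzyloxyphenyl)-5-(triisopropylsilyloxy)-1,4-benzoquinone
Product: 15 2-benzyloxy-3,6-bis(4-benzyloxyphenyl)-5-hydroxy-1,4-benzoquinone
Conditions: TBAF, AcOH, THF, 0 °C
Reagents that add atoms: none
Why: Buffered fluoride desilylation cleaves the silyl vinylogous ester at O2 alone, leaving all benzyl ethers, and the acidic hydroxyquinone can be freed from phosphine and cobalt residues by base extraction.

**Step 8**
Reactants: 15 2-benzyloxy-3,6-bis(4-benzyloxyphenyl)-5-hydroxy-1,4-benzoquinone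
Product: 17 6-benzyloxy-4,7-bis(4-benzyloxyphenyl)-2-ethoxy-1,3-benzodioxol-5-ol (racemic), via triol 16 (not isolated)
Conditions: Na2S2O4, THF–H2O, rt, Ar; extraction under Ar; then HC(OEt)3, PPTS (cat.), toluene, 90–110 °C, EtOH distilled off
Reagents that add atoms: triethyl orthoformate, CCOC(OCC)OCC
Why: Dithionite reduction of the quinone is followed by reversible acid-catalysed orthoester exchange, which settles on the only five-membered ring available, the 1,3-benzodioxole across the adjacent free hydroxyls O1 and O2 (a tactic known from gallate-type phenols), so O4–H stays free beside the O5 benzyl ether and the orthoformate carbon is a racemic transient stereocentre.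

**Step 9**
Reactants: 17 6-benzyloxy-4,7-bis(4-benzyloxyphenyl)-2-ethoxy-1,3-benzodioxol-5-ol
Product: 18 5,6-bis(benzyloxy)-4,7-bis(4-benzyloxyphenyl)-2-ethoxy-1,3-benzodioxole
Conditions: BnBr, K2CO3, DMF, rt → 50 °C, Ar
Reagents that add atoms: benzyl bromide, BrCc1ccccc1
Why: Williamson etherification of the single free phenol O4 proceeds under base, to which the cyclic orthoformate is inert.

**Step 10**
Reactants: 18 5,6-bis(benzyloxy)-4,7-bis(4-benzyloxyphenyl)-2-ethoxy-1,3-benzodioxole
Product: 20 4,5-bis(benzyloxy)-3,6-bis(4-benzyloxyphenyl)benzene-1,2-diol, via monoformate 19 (not isolated)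
Conditions: 1 M aq HCl, THF, rt, Ar
Reagents that add atoms: none
Why: Acid hydrolysis of a cyclic orthoester is far faster than any reaction of benzyl aryl ethers, and the first-formed labile aryl formate is hydrolysed under the same conditions.

**Step 11**
Reactants: 20 4,5-bis(benzyloxy)-3,6-bis(4-benzyloxyphenyl)benzene-1,2-diol
Product: 21 4,5-bis(benzyloxy)-3,6-bis(4-benzyloxyphenyl)-1,2-phenylene dibenzoate
Conditions: BzCl, pyridine, DMAP (cat.), CH2Cl2, 0 °C → rt, Ar
Reagents that add atoms: benzoyl chloride, O=C(Cl)c1ccccc1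
Why: DMAP-catalysed acylation of the only two free hydroxyls (O1, O2) installs both benzoates, the nucleophilic catalyst compensating for the flanking aryl groups.

**Step 12**
Reactants: 21 4,5-bis(benzyloxy)-3,6-bis(4-benzyloxyphenyl)-1,2-phenylene dibenzoate
Product: 22 4,5-dihydroxy-3,6-bis(4-hydroxyphenyl)-1,2-phenylene dibenzoate (CNP0216579.0)
Conditions: H2 (1 atm), 10% Pd/C, EtOAc–THF, rt
Reagents that add atoms: none
Why: Catalytic hydrogenolysis removes the four benzyl aryl ethers under neutral conditions, while the aryl benzoates are inert and cannot migrate because the C3 and C6 aryl groups separate them from the new hydroxyls.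

**Compound list**
1 | 1-benzyloxy-4-bromobenzene | Brc1ccc(OCc2ccccc2)cc1 | starting material
2 | diisopropyl squarate | CC(C)OC1=C(OC(C)C)C(=O)C1=O | starting material
3 | 4-benzyloxyphenyllithium | [Li]c1ccc(OCc2ccccc2)cc1 | intermediate
4 | 4-(4-benzyloxyphenyl)-4-hydroxy-2,3-diisopropoxycyclobut-2-en-1-one (racemic) | O=C1C(OC(C)C)=C(OC(C)C)C1(O)c1ccc(OCc2ccccc2)cc1 | intermediate
5 | 3-(4-benzyloxyphenyl)-4-isopropoxycyclobut-3-ene-1,2-dione | CC(C)OC1=C(c2ccc(OCc3ccccc3)cc2)C(=O)C1=O | intermediate
6 | 3-(4-benzyloxyphenyl)-4-hydroxycyclobut-3-ene-1,2-dione | OC1=C(c2ccc(OCc3ccccc3)cc2)C(=O)C1=O | intermediate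
7 | 3-benzyloxy-4-(4-benzyloxyphenyl)cyclobut-3-ene-1,2-dione | O=C1C(=O)C(OCc2ccccc2)=C1c1ccc(OCc2ccccc2)cc1 | intermediate
8 | chlorobis(triphenylphosphine)[2-benzyloxy-3-(4-benzyloxyphenyl)maleoyl]cobalt | O=C1C(OCc2ccccc2)=C(c2ccc(OCc3ccccc3)cc2)C(=O)[Co-2]1(Cl)([P+](c1ccccc1)(c1ccccc1)c1ccccc1)[P+](c1ccccc1)(c1ccccc1)c1ccccc1 | intermediate
9 | 1-benzyloxy-4-ethynylbenzene | C#Cc1ccc(OCc2ccccc2)cc1 | starting material
10 | lithium (4-benzyloxyphenyl)acetylide | [Li]C#Cc1ccc(OCc2ccccc2)cc1 | intermediate
11 | lithium (4-benzyloxyphenyl)ynolate | [Li]OC#Cc1ccc(OCc2ccccc2)cc1 | intermediate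
12 | [(4-benzyloxyphenyl)ethynyloxy]triisopropylsilane | CC(C)[Si](OC#Cc1ccc(OCc2ccccc2)cc1)(C(C)C)C(C)C | intermediate
13 | bis(acetonitrile)bis(triphenylphosphine)[2-benzyloxy-3-(4-benzyloxyphenyl)maleoyl]cobalt tetrafluoroborate | CC#[N+][Co-3]1([N+]#CC)([P+](c2ccccc2)(c2ccccc2)c2ccccc2)([P+](c2ccccc2)(c2ccccc2)c2ccccc2)C(=O)C(OCc2ccccc2)=C(c2ccc(OCc3ccccc3)cc2)C1=O.F[B-](F)(F)F | intermediate
14 | 2-benzyloxy-3,6-bis(4-benzyloxyphenyl)-5-(triisopropylsilyloxy)-1,4-benzoquinone | O=C1C(O[Si](C(C)C)(C(C)C)C(C)C)=C(c2ccc(OCc3ccccc3)cc2)C(=O)C(OCc2ccccc2)=C1c1ccc(OCc2ccccc2)cc1 | intermediate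
15 | 2-benzyloxy-3,6-bis(4-benzyloxyphenyl)-5-hydroxy-1,4-benzoquinone | O=C1C(O)=C(c2ccc(OCc3ccccc3)cc2)C(=O)C(OCc2ccccc2)=C1c1ccc(OCc2ccccc2)cc1 | intermediate
16 | 5-benzyloxy-3,6-bis(4-benzyloxyphenyl)benzene-1,2,4-triol | Oc1c(O)c(-c2ccc(OCc3ccccc3)cc2)c(O)c(OCc2ccccc2)c1-c1ccc(OCc2ccccc2)cc1 | intermediate
17 | 6-benzyloxy-4,7-bis(4-benzyloxyphenyl)-2-ethoxy-1,3-benzodioxol-5-ol (racemic) | CCOC1Oc2c(O1)c(-c1ccc(OCc3ccccc3)cc1)c(O)c(OCc1ccccc1)c2-c1ccc(OCc2ccccc2)cc1 | intermediate
18 | 5,6-bis(benzyloxy)-4,7-bis(4-benzyloxyphenyl)-2-ethoxy-1,3-benzodioxole | CCOC1Oc2c(O1)c(-c1ccc(OCc3ccccc3)cc1)c(OCc1ccccc1)c(OCc1ccccc1)c2-c1ccc(OCc2ccccc2)cc1 | intermediate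
19 | 3,4-bis(benzyloxy)-2,5-bis(4-benzyloxyphenyl)-6-hydroxyphenyl formate | O=COc1c(O)c(-c2ccc(OCc3ccccc3)cc2)c(OCc2ccccc2)c(OCc2ccccc2)c1-c1ccc(OCc2ccccc2)cc1 | intermediate
20 | 4,5-bis(benzyloxy)-3,6-bis(4-benzyloxyphenyl)benzene-1,2-diol | Oc1c(O)c(-c2ccc(OCc3ccccc3)cc2)c(OCc2ccccc2)c(OCc2ccccc2)c1-c1ccc(OCc2ccccc2)cc1 | intermediate
21 | 4,5-bis(benzyloxy)-3,6-bis(4-benzyloxyphenyl)-1,2-phenylene dibenzoate | O=C(Oc1c(OC(=O)c2ccccc2)c(-c2ccc(OCc3ccccc3)cc2)c(OCc2ccccc2)c(OCc2ccccc2)c1-c1ccc(OCc2ccccc2)cc1)c1ccccc1 | intermediate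
22 | 4,5-dihydroxy-3,6-bis(4-hydroxyphenyl)-1,2-phenylene dibenzoate (CNP0216579.0) | O=C(Oc1c(OC(=O)c2ccccc2)c(-c2ccc(O)cc2)c(O)c(O)c1-c1ccc(O)cc1)c1ccccc1 | target

**Total step count:** 12
**Longest linear sequence:** 11 steps (steps 1–4 and 6–12); step 5 is the convergent branch.

**Steps most likely to fail**

1. Step 6.
   - Risk: the electron-rich alkyne may be protonated or ionised at the cationic metal centre and lost through hydrolysis or oligomerisation before it inserts. Tetrafluoroborate may strip the silyl group. Insertion may also run with poor head-to-tail selectivity. Early loss of silicon after ring closure would be harmless, since step 7 removes it anyway.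
   - Fallback (known chemistry): it sets out from 1 and returns at 15. Compound 1 would be lithiated and borylated (n-BuLi; B(OiPr)3; aqueous acid) to 4-benzyloxyphenylboronic acid F1.
   - Commercial tetrabromo-1,4-benzoquinone and sodium benzyloxide would give 2,5-bis(benzyloxy)-3,6-dibromo-1,4-benzoquinone F2 by twofold addition–elimination.
   - A double Suzuki–Miyaura coupling of F1 with F2 (Pd(PPh3)4, CsF, dioxane) would give 2,5-bis(benzyloxy)-3,6-bis(4-benzyloxyphenyl)-1,4-benzoquinone F3, the para relation of the aryl groups being fixed by the dibromide.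
   - One equivalent of NaOH in THF–water would saponify a single vinylogous ester and give 15, because the resulting quinone anion resists a second hydrolysis.

2. Step 8.
   - Risk: the electron-rich triol may be re-oxidised by air during transfer. Orthoester exchange may be slow or incomplete at a catechol flanked by two twisted aryl rings.
   - Fallback: it sets out from 15 and returns at 20. The silver salt of 15 (Ag2O, toluene, dark) would be alkylated with BnBr.
   - With silver held between O1 and O2, the vinylogous oxygen O4 is the exposed nucleophile. This is the pattern seen when silver salts of 2-hydroxy-1,4-naphthoquinones give 4-alkoxy-1,2-naphthoquinones.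
   - The product would be 4,5-bis(benzyloxy)-3,6-bis(4-benzyloxyphenyl)-1,2-benzoquinone F4, and Na2S2O4 would reduce it directly to 20. The triol and both orthoformates are bypassed.

3. Step 5.
   - Risk: oxygen transfer to a conjugated aryl acetylide may be incomplete. The ynol ether may be lost by hydrolysis during work-up or chromatography.
   - Fallback: it sets out from 1 and returns at 12. Aryllithium 3 made from 1 would be quenched with methyl chloroformate to methyl 4-benzyloxybenzoate F5.
   - A Kowalski ester homologation would follow. CH2Br2 and lithium tetramethylpiperidide at −78 °C would give the lithium enolate of 2,2-dibromo-1-(4-benzyloxyphenyl)ethanone F6.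
   - A measured amount of n-BuLi and warming would trigger bromine–lithium exchange and 1,2-aryl shift to the same ynolate 11, which TIPSOTf would silylate on oxygen to 12.

**Further compounds**
F1 | step 6 | 4-benzyloxyphenylboronic acid | OB(O)c1ccc(OCc2ccccc2)cc1
F2 | step 6 | 2,5-bis(benzyloxy)-3,6-dibromo-1,4-benzoquinone | O=C1C(Br)=C(OCc2ccccc2)C(=O)C(Br)=C1OCc1ccccc1
F3 | step 6 | 2,5-bis(benzyloxy)-3,6-bis(4-benzyloxyphenyl)-1,4-benzoquinone | O=C1C(OCc2ccccc2)=C(c2ccc(OCc3ccccc3)cc2)C(=O)C(OCc2ccccc2)=C1c1ccc(OCc2ccccc2)cc1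
F4 | step 8 | 4,5-bis(benzyloxy)-3,6-bis(4-benzyloxyphenyl)-1,2-benzoquinone | O=C1C(=O)C(c2ccc(OCc3ccccc3)cc2)=C(OCc2ccccc2)C(OCc2ccccc2)=C1c1ccc(OCc2ccccc2)cc1
F5 | step 5 | methyl 4-benzyloxybenzoate | COC(=O)c1ccc(OCc2ccccc2)cc1
F6 | step 5 | 2,2-dibromo-1-(4-benzyloxyphenyl)ethanone | O=C(C(Br)Br)c1ccc(OCc2ccccc2)cc1
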